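## Retrosynthetic overview

- **Feature:** in the cyclohexane ring C5–C6–C7–C8–C9–C10, the fusion carbon C7 stands between two equatorial carbinol carbons, C6 (lactone oxygen) and C8 (ester oxygen). Both ring bonds of C7 are therefore nitroaldol bonds.
- **Key cut:** breaking C6–C7 and C7–C8 gives a 1,5-dialdehyde (C6 and C8 as CHO, C5 and C10 already set) and a 3-silyloxy-1-nitropropane that supplies C7, C11 and C12. The nitro group is a traceless activator.
- **C5 and C10:** both are set together by an enantioselective boron-enolate Ireland–Claisen rearrangement of a geometrically pure (E)-allylic 3-methylbut-3-enoate.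
- **Ring order:** the cyclohexane forms first (double Henry). The γ-lactone O6–C12 follows by oxidative lactonisation after O8 silylation and radical denitration, and then the C13 methylene is added.
- **Side chain:** it enters last as a dioxepine-carboxylic acid whose seven-membered acetonide locks the (E) geometry and is removed by mild acid.

Key step: step 8

**Numbering (elemane):**
- C5 is the CH bearing isopropenyl (C4, C3, C15), C6 is CH–O (lactone), C7 is the fusion CH, C8 is CH–O (ester) and C9 is CH2.
- C10 is the quaternary carbon bearing methyl C14 and vinyl C1=C2; C11, C12 and C13 are the lactone α-carbon, carbonyl and methylene.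
- The target is (5R,6S,7S,8R,10R). All ring substituents are equatorial except the axial C10 methyl.
- The CIP letter at C7 changes with the group on O8, but the geometry does not.

**Assumption:** the sense of induction of the diazaborolidine controller in step 3 is assigned by analogy with simpler allylic esters. The (S,S) form is written, and the equally available (R,R) form is used if correlation of the rearranged acid shows the opposite sense.

## Route

Step 1
Reactants: 1 tert-butyl(but-3-yn-1-yloxy)dimethylsilane
Product: 4 (E)-5-(tert-butyldimethylsilyloxy)-3-methylpent-2-en-1-ol, via alkenylalane 2 (not isolated), via lithium alanate 3 (not isolated)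
Conditions: Me3Al, Cp2ZrCl2 (cat.), CH2Cl2, 0 °C to rt; n-BuLi, THF–hexane, −30 °C; (CH2O)n, rt; aq. work-up
Reagents that add atoms: trimethylaluminium C[Al](C)C; paraformaldehyde (as formaldehyde) C=O
Why: Negishi zirconium-catalysed carboalumination adds methyl and aluminium syn across the terminal alkyne with aluminium at the terminus, and hydroxymethylation of the derived alanate keeps that geometry, so the (E)-trisubstituted alkene that later encodes C10 should form free of its (Z) isomer.

Step 2
Reactants: 4 (E)-5-(tert-butyldimethylsilyloxy)-3-methylpent-2-en-1-ol; 5 3-methylbut-3-enoic acid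
Product: 6 (E)-5-(tert-butyldimethylsilyloxy)-3-methylpent-2-en-1-yl 3-methylbut-3-enoate
Conditions: EDC·HCl, DMAP (cat.), CH2Cl2, 0 °C to rt
Reagents that add atoms: none
Why: Steglich-type carbodiimide esterification of a primary allylic alcohol, in which only catalytic DMAP at low temperature should keep the β,γ-double bond of 5 out of conjugation.

Step 3
Reactants: 6 (E)-5-(tert-butyldimethylsilyloxy)-3-methylpent-2-en-1-yl 3-methylbut-3-enoate
Product: 8 (2R,3R)-3-[2-(tert-butyldimethylsilyloxy)ethyl]-3-methyl-2-(prop-1-en-2-yl)pent-4-enoic acid, via boron ketene acetal 7 (not isolated)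
Conditions: (4S,5S)-2-bromo-1,3-bis[3,5-bis(trifluoromethyl)phenylsulfonyl]-4,5-diphenyl-1,3,2-diazaborolidine (from the (S,S)-bis-sulfonamide and BBr3, CH2Cl2, rt, then evaporation), Et3N, toluene–hexane, −78 °C, then −20 to 4 °C; aq. work-up
Reagents that add atoms: none
Why: Soft enolisation with the C2-symmetric bromoborane and Et3N in a non-polar medium should give the E(O) boron ketene acetal 7 (isopropenyl cis to the allyloxy oxygen), which undergoes an enantioselective Ireland–Claisen [3,3] rearrangement through a chair with the silyloxyethyl arm of the (E)-alkene pseudo-equatorial and the methyl pseudo-axial, so enolate and alkene geometry fix the C5/C10 relative configuration and the sulfonamide-shielded boron ligand selects the enolate face and thus the absolute (5R,10R) configuration.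

Step 4
Reactants: 8 (2R,3R)-3-[2-(tert-butyldimethylsilyloxy)ethyl]-3-methyl-2-(prop-1-en-2-yl)pent-4-enoic acid
Product: 9 (2R,3R)-3-[2-(tert-butyldimethylsilyloxy)ethyl]-3-methyl-2-(prop-1-en-2-yl)pent-4-en-1-ol
Conditions: LiAlH4, Et2O, 0 °C to reflux; aq. work-up
Reagents that add atoms: none
Why: Hydride reduction of a carboxylic acid, in which immediate carboxylate formation protects C5–H from exchange and the alkenes and the silyl ether are inert.

Step 5
Reactants: 9 (2R,3R)-3-[2-(tert-butyldimethylsilyloxy)ethyl]-3-methyl-2-(prop-1-en-2-yl)pent-4-en-1-ol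
Product: 10 (2R,3R)-3-ethenyl-3-methyl-2-(prop-1-en-2-yl)pentane-1,5-diol
Conditions: CSA (cat.), MeOH, 0 °C to rt
Reagents that add atoms: none
Why: Acid-catalysed methanolysis of an unhindered primary TBS ether, mild enough to leave the 1,5-diene untouched.

Step 6
Reactants: 10 (2R,3R)-3-ethenyl-3-methyl-2-(prop-1-en-2-yl)pentane-1,5-diol
Product: 11 (2R,3R)-3-ethenyl-3-methyl-2-(prop-1-en-2-yl)pentanedial
Conditions: (COCl)2, DMSO, CH2Cl2, −78 °C; i-Pr2NEt, −78 to −30 °C; cold pH 7 buffer; used crude at once
Reagents that add atoms: none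
Why: In the Swern oxidation both hydroxyls become alkoxysulfonium ions before any base is present, so no lactol or lactone can form, and the hindered base with a cold neutral quench should keep C5 configured and the isopropenyl group unconjugated.

Step 7
Reactants: 12 3-nitropropan-1-ol
Product: 13 tert-butyldimethyl(3-nitropropoxy)silane
Conditions: TBSCl, imidazole, CH2Cl2, 0 °C to rt
Reagents that add atoms: tert-butyldimethylsilyl chloride CC(C)(C)[Si](C)(C)Cl
Why: Standard imidazole-promoted silylation of a primary alcohol, and with the oxygen γ to the nitro carbon the later nitronate has no β-leaving group.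

Step 8
Reactants: 11 (2R,3R)-3-ethenyl-3-methyl-2-(prop-1-en-2-yl)pentanedial; 13 tert-butyldimethyl(3-nitropropoxy)silane
Product: 15 (5R,6S,7R,8R,10R)-nitrodiol = (1R,2R,3S,4R,5R)-2-[2-(tert-butyldimethylsilyloxy)ethyl]-5-ethenyl-5-methyl-2-nitro-4-(prop-1-en-2-yl)cyclohexane-1,3-diol, via mono-nitroaldol 14 (not isolated)
Conditions: 13 (1.05 equiv), Et3N (0.3 equiv), THF–i-PrOH 1:1, 0 °C to rt
Reagents that add atoms: none
Why: Et3N reversibly forms the nitronate of 13, which adds first to the unhindered C8 aldehyde to give 14 (held largely as its O8-to-C6 lactol), and the still acidic C7–H of 14 is removed again so that the new nitronate attacks the C6 aldehyde. The closest known reaction is the double Henry (nitroaldol) cyclisation of 1,5-dialdehydes with nitromethane, nitroethane or 2-nitroethanol to 2-nitrocyclohexane-1,3-diols. The cyclohexane closes in a 6-exo-trig (enolexo) mode, helped by the Thorpe–Ingold effect of quaternary C10. Every C–C bond formed is reversible under these conditions, so C6 and C8 are set thermodynamically: with C5 and C10 fixed the ring adopts the chair with isopropenyl and vinyl equatorial and the C10 methyl axial, and an axial hydroxyl at C6 or C8 would be syn-axial to that methyl, so both hydroxyls should end equatorial. C7 follows the same equilibrium (chain equatorial and nitro axial is drawn), but its configuration is provisional because step 10 erases it. The selectivity needed is deprotonation of the nitroalkane rather than C5–H, and it is secured by the gap of several pKa units, by the shielding of C5–H next to quaternary C10, and by the short lifetime of the free C6 aldehyde, which is masked as the lactol.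

Step 9
Reactants: 15 (5R,6S,7R,8R,10R)-nitrodiol
Product: 16 (5R,6S,7S,8R,10R)-8-O-TBS nitro alcohol
Conditions: TBSOTf (1.05 equiv), 2,6-lutidine, CH2Cl2, −78 °C
Reagents that add atoms: tert-butyldimethylsilyl triflate CC(C)(C)[Si](C)(C)OS(=O)(=O)C(F)(F)F
Why: Site-selective silylation, because O8 has the C9 methylene as a neighbour whereas O6 is wedged between isopropenyl-bearing C5 and quaternary C7, and the weak hindered base should not trigger a retro-Henry reaction.

Step 10
Reactants: 16 (5R,6S,7S,8R,10R)-8-O-TBS nitro alcohol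
Product: 17 (5R,6S,7R,8R,10R)-denitrated bis-silyl ether with free O6–H
Conditions: Bu3SnH (5 equiv), AIBN (portions), toluene (concentrated), 100 °C
Reagents that add atoms: none
Why: Radical denitration of a tertiary nitroalkane, in which the stannyl radical adds to a nitro oxygen, C–N scission gives the C7 radical, and hydrogen should transfer along the axial direction (the face of H5 and axial H9) while the C11 chain settles equatorial, which sets C7–H trans to H6 and H8; the high stannane concentration outruns any attack on the C10 vinyl group.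

Step 11
Reactants: 17 (5R,6S,7R,8R,10R)-denitrated bis-silyl ether
Product: 18 (5R,6S,7R,8R,10R)-6,12-diol with O8–TBS
Conditions: CSA (cat.), MeOH–CH2Cl2, 0 °C
Reagents that add atoms: none
Why: Selective acid methanolysis, because the unhindered primary TBS ether is cleaved far faster than the secondary ring TBS ether at O8.

Step 12
Reactants: 18 (5R,6S,7R,8R,10R)-6,12-diol with O8–TBS
Product: 20 (5R,6S,7R,8R,10R)-8-O-TBS 6,12-olide, via lactol 19 (not isolated)
Conditions: TEMPO (cat.), PhI(OAc)2, CH2Cl2, rt
Reagents that add atoms: none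
Why: Oxidative lactonisation of a 1,4-diol, in which the oxoammonium species oxidises only the primary alcohol, the aldehyde is captured by O6–H (the only free hydroxyl) as the trans-fused lactol 19, and this is oxidised on to the γ-lactone without touching a stereocentre.

Step 13
Reactants: 20 (5R,6S,7R,8R,10R)-8-O-TBS 6,12-olide
Product: 22 11-(dimethylaminomethyl) lactone (either C11 epimer), via lithium enolate 21 (not isolated)
Conditions: LDA, THF, −78 °C; CH2=NMe2+ I−, −78 °C to rt
Reagents that add atoms: Eschenmoser's salt C=[N+](C)C.[I-]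
Why: Mannich aminomethylation of a lactone enolate that has no β-leaving group on C7; the new C11 centre is temporary and is removed in the next step.

Step 14
Reactants: 22 11-(dimethylaminomethyl) lactone
Product: 24 (5R,6S,7R,8R,10R)-8-O-TBS α-methylene-γ-lactone, via ammonium iodide 23 (not isolated)
Conditions: MeI, MeOH, rt; evaporate; NaHCO3, CH2Cl2–H2O, rt
Reagents that add atoms: none
Why: Exhaustive methylation followed by Hofmann-type E1cB loss of trimethylamine, the standard way from a Mannich base to an α-methylene lactone.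

Step 15
Reactants: 24 (5R,6S,7R,8R,10R)-8-O-TBS α-methylene-γ-lactone
Product: 25 (3aS,4R,6R,7R,7aS)-6-ethenyl-4-hydroxy-6-methyl-3-methylidene-7-(prop-1-en-2-yl)hexahydro-1-benzofuran-2(3H)-one
Conditions: 48% aq. HF, MeCN, 0 °C to rt
Reagents that add atoms: none
Why: Desilylation with acidic fluoride generates no alkoxide, so translactonisation to O8 and conjugate addition to C13 are avoided.

Step 16
Reactants: 26 but-2-yne-1,4-diol
Product: 27 (E)-2-(tributylstannyl)but-2-ene-1,4-diol
Conditions: Bu3SnH, PdCl2(PPh3)2 (cat.), THF, 0 °C to rt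
Reagents that add atoms: tributyltin hydride CCCC[SnH](CCCC)CCCC
Why: Palladium-catalysed syn-hydrostannation of a symmetrical alkyne raises no regiochemical question and places the two hydroxymethyl groups cis to each other.

Step 17
Reactants: 27 (E)-2-(tributylstannyl)but-2-ene-1,4-diol
Product: 28 tributyl(2,2-dimethyl-4,7-dihydro-1,3-dioxepin-5-yl)stannane
Conditions: 2,2-dimethoxypropane, PPTS (cat.), CH2Cl2, rt
Reagents that add atoms: 2,2-dimethoxypropane COC(C)(C)OC
Why: In this acetal exchange only cis-disposed hydroxymethyl groups can close the seven-membered ring, which locks the alkene geometry, and PPTS is too weak to protodestannylate.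

Step 18
Reactants: 28 tributyl(2,2-dimethyl-4,7-dihydro-1,3-dioxepin-5-yl)stannane
Product: 30 2,2-dimethyl-4,7-dihydro-1,3-dioxepine-5-carboxylic acid, via vinyllithium 29 (not isolated)
Conditions: n-BuLi, THF, −78 °C; CO2; cold dilute HCl to pH 4
Reagents that add atoms: carbon dioxide O=C=O
Why: Tin–lithium exchange followed by carboxylation, run at −78 °C, where 2-lithioallyl ethers do not lose alkoxide.

Step 19
Reactants: 25 8-hydroxy α-methylene-γ-lactone; 30 2,2-dimethyl-4,7-dihydro-1,3-dioxepine-5-carboxylic acid
Product: 31 8-O-(2,2-dimethyl-4,7-dihydro-1,3-dioxepine-5-carbonyl) lactone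
Conditions: EDC·HCl, DMAP, CH2Cl2, 0 °C to rt
Reagents that add atoms: none
Why: Steglich esterification of the single free, equatorial C8 hydroxyl proceeds with retention at C8, under conditions routinely tolerated by α-methylene lactones.

Step 20
Reactants: 31 8-O-(2,2-dimethyl-4,7-dihydro-1,3-dioxepine-5-carbonyl) lactone
Product: 32 target, (3aS,4R,6R,7R,7aS)-6-ethenyl-6-methyl-3-methylidene-2-oxo-7-(prop-1-en-2-yl)octahydro-1-benzofuran-4-yl (2E)-4-hydroxy-2-(hydroxymethyl)but-2-enoate
Conditions: AcOH–H2O–THF 3:1:1, rt
Reagents that add atoms: none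
Why: Acid-catalysed hydrolysis of a strained seven-membered acetonide frees both hydroxymethyl groups, which stay cis to each other, so the ester carbonyl is trans to C4' (E) and cannot lactonise.

## Compound list

1 | tert-butyl(but-3-yn-1-yloxy)dimethylsilane | C#CCCO[Si](C)(C)C(C)(C)C | starting material
2 | (E)-[4-(tert-butyldimethylsilyloxy)-2-methylbut-1-en-1-yl]dimethylalane | C[Al](C)/C=C(\C)CCO[Si](C)(C)C(C)(C)C | intermediate
3 | lithium butyl[(E)-4-(tert-butyldimethylsilyloxy)-2-methylbut-1-en-1-yl]dimethylalanate | [Li+].CCCC[Al-](C)(C)/C=C(\C)CCO[Si](C)(C)C(C)(C)C | intermediate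
4 | (E)-5-(tert-butyldimethylsilyloxy)-3-methylpent-2-en-1-ol | OC/C=C(\C)CCO[Si](C)(C)C(C)(C)C | intermediate
5 | 3-methylbut-3-enoic acid | C=C(C)CC(=O)O | starting material
6 | (E)-5-(tert-butyldimethylsilyloxy)-3-methylpent-2-en-1-yl 3-methylbut-3-enoate | C=C(C)CC(=O)OC/C=C(\C)CCO[Si](C)(C)C(C)(C)C | intermediate
7 | E(O) boron ketene acetal of 6 bearing the (4S,5S)-diazaborolidine | C=C(C)/C=C(\OC/C=C(\C)CCO[Si](C)(C)C(C)(C)C)OB1N(S(=O)(=O)c2cc(C(F)(F)F)cc(C(F)(F)F)c2)[C@@H](c2ccccc2)[C@H](c2ccccc2)N1S(=O)(=O)c1cc(C(F)(F)F)cc(C(F)(F)F)c1 | intermediate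
8 | (2R,3R)-3-[2-(tert-butyldimethylsilyloxy)ethyl]-3-methyl-2-(prop-1-en-2-yl)pent-4-enoic acid | OC(=O)[C@H](C(C)=C)[C@@](C)(C=C)CCO[Si](C)(C)C(C)(C)C | intermediate
9 | (2R,3R)-3-[2-(tert-butyldimethylsilyloxy)ethyl]-3-methyl-2-(prop-1-en-2-yl)pent-4-en-1-ol | OC[C@H](C(C)=C)[C@@](C)(C=C)CCO[Si](C)(C)C(C)(C)C | intermediate
10 | (2R,3R)-3-ethenyl-3-methyl-2-(prop-1-en-2-yl)pentane-1,5-diol | OC[C@H](C(C)=C)[C@@](C)(C=C)CCO | intermediate
11 | (2R,3R)-3-ethenyl-3-methyl-2-(prop-1-en-2-yl)pentanedial | O=C[C@H](C(C)=C)[C@@](C)(C=C)CC=O | intermediate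
12 | 3-nitropropan-1-ol | [O-][N+](=O)CCCO | starting material
13 | tert-butyldimethyl(3-nitropropoxy)silane | [O-][N+](=O)CCCO[Si](C)(C)C(C)(C)C | intermediate
14 | open mono-nitroaldol (C7–C8 made, C6 still CHO, mixture at C7 and C8, in equilibrium with its lactol) | O=C[C@H](C(C)=C)[C@@](C)(C=C)CC(O)C([N+](=O)[O-])CCO[Si](C)(C)C(C)(C)C | intermediate
15 | (1R,2R,3S,4R,5R)-2-[2-(tert-butyldimethylsilyloxy)ethyl]-5-ethenyl-5-methyl-2-nitro-4-(prop-1-en-2-yl)cyclohexane-1,3-diol | C=C[C@@]1(C)C[C@@H](O)[C@]([N+](=O)[O-])(CCO[Si](C)(C)C(C)(C)C)[C@@H](O)[C@@H]1C(=C)C | intermediate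
16 | 8-O-TBS ether of 15, O6–H free, (5R,6S,7S,8R,10R) | C=C[C@@]1(C)C[C@@H](O[Si](C)(C)C(C)(C)C)[C@]([N+](=O)[O-])(CCO[Si](C)(C)C(C)(C)C)[C@@H](O)[C@@H]1C(=C)C | intermediate
17 | denitrated bis-silyl ether, C11 chain equatorial, (5R,6S,7R,8R,10R) | C=C[C@@]1(C)C[C@@H](O[Si](C)(C)C(C)(C)C)[C@H](CCO[Si](C)(C)C(C)(C)C)[C@@H](O)[C@@H]1C(=C)C | intermediate
18 | 6,12-diol with O8–TBS, (5R,6S,7R,8R,10R) | C=C[C@@]1(C)C[C@@H](O[Si](C)(C)C(C)(C)C)[C@H](CCO)[C@@H](O)[C@@H]1C(=C)C | intermediate
19 | trans-fused 6,12-lactol (mixture at C12) | C=C[C@@]1(C)C[C@@H](O[Si](C)(C)C(C)(C)C)[C@@H]2CC(O)O[C@H]2[C@@H]1C(=C)C | intermediate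
20 | 8-O-TBS trans-fused 6,12-olide, (5R,6S,7R,8R,10R) | C=C[C@@]1(C)C[C@@H](O[Si](C)(C)C(C)(C)C)[C@@H]2CC(=O)O[C@H]2[C@@H]1C(=C)C | intermediate
21 | lithium enolate of 20 | C=C[C@@]1(C)C[C@@H](O[Si](C)(C)C(C)(C)C)[C@@H]2C=C([O-])O[C@H]2[C@@H]1C(=C)C.[Li+] | intermediate
22 | 11-(dimethylaminomethyl) lactone (C11 undefined) | C=C[C@@]1(C)C[C@@H](O[Si](C)(C)C(C)(C)C)[C@@H]2C(CN(C)C)C(=O)O[C@H]2[C@@H]1C(=C)C | intermediate
23 | 11-(trimethylammoniomethyl) lactone iodide | C=C[C@@]1(C)C[C@@H](O[Si](C)(C)C(C)(C)C)[C@@H]2C(C[N+](C)(C)C)C(=O)O[C@H]2[C@@H]1C(=C)C.[I-] | intermediate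
24 | 8-O-TBS α-methylene-γ-lactone, (5R,6S,7R,8R,10R) | C=C[C@@]1(C)C[C@@H](O[Si](C)(C)C(C)(C)C)[C@@H]2C(=C)C(=O)O[C@H]2[C@@H]1C(=C)C | intermediate
25 | (3aS,4R,6R,7R,7aS)-6-ethenyl-4-hydroxy-6-methyl-3-methylidene-7-(prop-1-en-2-yl)hexahydro-1-benzofuran-2(3H)-one | C=C[C@@]1(C)C[C@@H](O)[C@@H]2C(=C)C(=O)O[C@H]2[C@@H]1C(=C)C | intermediate
26 | but-2-yne-1,4-diol | OCC#CCO | starting material
27 | (E)-2-(tributylstannyl)but-2-ene-1,4-diol | OC/C=C(CO)/[Sn](CCCC)(CCCC)CCCC | intermediate
28 | tributyl(2,2-dimethyl-4,7-dihydro-1,3-dioxepin-5-yl)stannane | CC1(C)OCC=C([Sn](CCCC)(CCCC)CCCC)CO1 | intermediate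
29 | (2,2-dimethyl-4,7-dihydro-1,3-dioxepin-5-yl)lithium | [Li]C1=CCOC(C)(C)OC1 | intermediate
30 | 2,2-dimethyl-4,7-dihydro-1,3-dioxepine-5-carboxylic acid | CC1(C)OCC=C(C(=O)O)CO1 | intermediate
31 | 8-O-(2,2-dimethyl-4,7-dihydro-1,3-dioxepine-5-carbonyl) α-methylene-γ-lactone, (5R,6S,7S,8R,10R) | C=C[C@@]1(C)C[C@@H](OC(=O)C2=CCOC(C)(C)OC2)[C@@H]3C(=C)C(=O)O[C@H]3[C@@H]1C(=C)C | intermediate
32 | CNP0309506.1, (5R,6S,7S,8R,10R) | C=C[C@@]1(C)C[C@@H](OC(=O)/C(=C/CO)CO)[C@@H]2C(=C)C(=O)O[C@H]2[C@@H]1C(=C)C | target

## Step count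

- Total steps: 20
- Longest linear sequence: 16 (steps 1–6, 8–15, 19, 20)

## Steps most likely to fail

**1. Step 8 (double Henry annulation).**

What may go wrong:
- The second, hindered closure to a tertiary nitro centre may lie on the side of the open mono-adduct and its lactol.
- Intermolecular addition may give oligomers.
- Long contact with the amine may epimerise C5 or move the isopropenyl double bond into conjugation with the C6 aldehyde.

The fallback sets out from 9 and comes back at 16. The two bonds to C7 are made one at a time, and C6 stays at the alcohol level until the end. Alcohol 9 is etherified with 4-methoxybenzyl trichloroacetimidate and catalytic CSA to the 4-methoxybenzyl ether F1. TBAF frees the primary alcohol F2, and Dess–Martin periodinane gives the aldehyde F3. A Henry reaction of F3 with 13 under Cu(OAc)2 and a chiral bis(oxazoline) ligand sets C8 by catalyst control and gives the nitro alcohol F4, whose mixture at C7 is of no consequence. TBSOTf and 2,6-lutidine then give the bis-silyl ether F5. DDQ removes the benzyl ether to give the primary alcohol F6, and buffered Dess–Martin oxidation gives the nitro aldehyde F7. A short treatment of F7 with catalytic Et3N closes C6–C7 in an intramolecular Henry reaction, in which O6 again ends equatorial by equilibration. The product is 16, so step 9 is no longer needed.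

**2. Step 3 (enantioselective Ireland–Claisen).**

What may go wrong:
- Control of the boron enolate geometry may be incomplete.
- Facial discrimination may erode at the temperature needed to build a quaternary centre.
- The β,γ-unsaturated ester may drift into conjugation before it is enolised.

The fallback sets out from 6 and comes back at 8. Relative and absolute control are separated. LDA in THF at −78 °C followed by TMSCl gives the E(O) trimethylsilyl ketene acetal F8. On warming, F8 rearranges through the same chair, and acidic work-up gives the racemic acid F9 with the required relative configuration. Fractional crystallisation with 1-phenylethylamine, using the enantiomer that gives the less soluble salt with 8, provides the diastereomerically pure ammonium salt F10. The configuration of F10 is to be established by crystallography, and acidification returns 8.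

**3. Step 10 (radical denitration).**

What may go wrong:
- Hydrogen may transfer to the wrong face of the C7 radical, because the bulky O8 silyl ether disfavours the equatorial position of the C11 chain.
- The radical may be captured by the C10 vinyl group.
- The remaining β-nitro alcohol may undergo thermal retro-nitroaldol cleavage.

The fallback sets out from 15 and comes back at 17. The order of events is inverted, so the stereodetermining hydrogen transfer takes place on a radical flanked by two small hydroxyls. Nitrodiol 15 is denitrated directly with Bu3SnH and AIBN to the nitro-free diol F11, on which any C7 epimer should be easier to separate. O8 is then distinguished from the doubly flanked O6 by TBSOTf and 2,6-lutidine at −78 °C, which gives 17.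

## Further compounds

F1 | step 8 | 4-methoxybenzyl ether of 9 | COc1ccc(COC[C@H](C(C)=C)[C@@](C)(C=C)CCO[Si](C)(C)C(C)(C)C)cc1
F2 | step 8 | (3R,4R)-3-ethenyl-4-[(4-methoxybenzyloxy)methyl]-3,5-dimethylhex-5-en-1-ol | COc1ccc(COC[C@H](C(C)=C)[C@@](C)(C=C)CCO)cc1
F3 | step 8 | C8 aldehyde with O6 as 4-methoxybenzyl ether | COc1ccc(COC[C@H](C(C)=C)[C@@](C)(C=C)CC=O)cc1
F4 | step 8 | (8R)-nitro alcohol, mixture at C7 | COc1ccc(COC[C@H](C(C)=C)[C@@](C)(C=C)C[C@@H](O)C([N+](=O)[O-])CCO[Si](C)(C)C(C)(C)C)cc1
F5 | step 8 | 8-O-TBS ether of F4 | COc1ccc(COC[C@H](C(C)=C)[C@@](C)(C=C)C[C@@H](O[Si](C)(C)C(C)(C)C)C([N+](=O)[O-])CCO[Si](C)(C)C(C)(C)C)cc1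
F6 | step 8 | C6 primary alcohol from F5 | OC[C@H](C(C)=C)[C@@](C)(C=C)C[C@@H](O[Si](C)(C)C(C)(C)C)C([N+](=O)[O-])CCO[Si](C)(C)C(C)(C)C
F7 | step 8 | C6 nitro aldehyde | O=C[C@H](C(C)=C)[C@@](C)(C=C)C[C@@H](O[Si](C)(C)C(C)(C)C)C([N+](=O)[O-])CCO[Si](C)(C)C(C)(C)C
F8 | step 3 | E(O) trimethylsilyl ketene acetal of 6 | C=C(C)/C=C(\OC/C=C(\C)CCO[Si](C)(C)C(C)(C)C)O[Si](C)(C)C
F9 | step 3 | racemic acid (8 and its mirror image) | OC(=O)[C@H](C(C)=C)[C@@](C)(C=C)CCO[Si](C)(C)C(C)(C)C.OC(=O)[C@@H](C(C)=C)[C@](C)(C=C)CCO[Si](C)(C)C(C)(C)C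
F10 | step 3 | 1-phenylethylammonium salt of 8 (one amine enantiomer, its stereocentre left unspecified in the SMILES) | OC(=O)[C@H](C(C)=C)[C@@](C)(C=C)CCO[Si](C)(C)C(C)(C)C.CC(N)c1ccccc1
F11 | step 10 | nitro-free 6,8-diol, C11 chain equatorial, (5R,6S,7S,8R,10R) | C=C[C@@]1(C)C[C@@H](O)[C@H](CCO[Si](C)(C)C(C)(C)C)[C@@H](O)[C@@H]1C(=C)C
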